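**Plan**
- Retrosynthesis: remove the three esters (O5 benzoate via a C4,C5-orthobenzoate, O3 acetate, O7 benzoate) and raise C7 to an acyl group. Then cut the ring bond C1–C6 and the C1=C2 alkene, which leads to D-arabinose and a two-carbon ylide.
- Enabling feature (C1 bears C7H2OBz, C2 = vinyl CH, C3 OAc, C4 OH, C5 OBz, C6 OH): inside the single carbocycle, C6(OH)–C1(C7)=C2 is an α-(hydroxyalkyl)acrylate array, the signature of a Morita–Baylis–Hillman adduct. C3/C4/C5 (trans, then cis) map onto C2/C3/C4 of D-arabinose.
- Forward: the chain is joined first by Wittig olefination of arabinose 3,4-acetonide (C1=C2). The terminal carbinol then becomes the C6 aldehyde, and the only ring closes in step 7 by phosphine-catalysed C1–C6 bond formation.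
- The acceptor is an S-ethyl thiol ester rather than an oxo ester, because β-substituted, γ-branched oxo-enoates take up phosphines too slowly for a clean six-ring closure.
- Stereochemistry: C3, C4 and C5 come unchanged from D-arabinose. C6 is set in the ring closure, trans to C5–O, by the cis-fused dioxolane template under reversible aldol conditions.
- End game: orthogonal silyl ethers (C3 TES, C6 TIPS) and the acetonide let O7, O3 and O5 be acylated one after the other. O6 is freed last under acidic fluoride so that no ester migrates.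

Key step: step 7

Convention: target numbering is used for all intermediates. With the ring drawn so that C1 to C6 run clockwise, β is above and α below the plane. The target is 3β-OAc, 4α-OH, 5α-OBz, 6β-OH = (3R,4S,5R,6S). TES = triethylsilyl, TIPS = triisopropylsilyl.
Assumption: ylide 9 is treated as not purchasable and is therefore prepared (steps 2 and 3).

**Step 1**
Reactants: 1 D-arabinose; 2 2,2-dimethoxypropane
Product: 3 3,4-O-isopropylidene-D-arabinopyranose (anomeric mixture)
Conditions: 2 (1.5 equiv), p-TsOH·H2O (cat.), DMF, rt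
Reagents that add atoms: 2,2-dimethoxypropane (2), COC(C)(C)OC
Why: Acid-catalysed transketalisation (acetonide formation) with limited reagent should engage the cis-vicinal O3/O4 diol of the pyranose form, leaving the lactol and O2 free and touching no stereocentre.

**Step 2**
Reactants: 4 bromoacetyl bromide; 5 ethanethiol
Product: 6 S-ethyl bromothioacetate
Conditions: pyridine (1.0 equiv), CH2Cl2, −20 to 0 °C
Reagents that add atoms: none
Why: S-acylation of the thiol at the acyl bromide (thioesterification) is far faster at low temperature than SN2 displacement at the CH2Br carbon.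

**Step 3**
Reactants: 6 S-ethyl bromothioacetate; 7 triphenylphosphine
Product: 9 S-ethyl (triphenylphosphoranylidene)thioacetate, via phosphonium bromide 8 (not isolated)
Conditions: PPh3, toluene, rt; then aq. Na2CO3, CH2Cl2, 0 °C
Reagents that add atoms: none
Why: SN2 quaternisation of the phosphine followed by deprotonation of the acidic salt with carbonate is the standard preparation of a stabilised Wittig ylide, and it is mild enough to spare the thiol ester.

**Step 4**
Reactants: 3 3,4-O-isopropylidene-D-arabinopyranose; 9 S-ethyl (triphenylphosphoranylidene)thioacetate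
Product: 10 S-ethyl (E)-2,3-dideoxy-5,6-O-isopropylidene-1-thio-D-arabino-hept-2-enonate (secondary C3-OH and primary C6-OH free)
Conditions: 9 (1.4 equiv), PhCO2H (10 mol %), CH2Cl2, 40 °C
Reagents that add atoms: none
Why: Wittig olefination of the hydroxy aldehyde in equilibrium with the lactol by a stabilised ylide should give the E-enethioate, the weak acid speeding ring opening and keeping the medium non-basic so that the liberated primary hydroxyl does not add to the acceptor, while C3–C5 are carried over untouched.

**Step 5**
Reactants: 10 diol enethioate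
Product: 11 S-ethyl (E)-2,3-dideoxy-5,6-O-isopropylidene-4,7-bis-O-(triethylsilyl)-1-thio-D-arabino-hept-2-enonate
Conditions: TESCl (2.4 equiv), imidazole (5 equiv), CH2Cl2, 0 °C
Reagents that add atoms: chlorotriethylsilane, CC[Si](Cl)(CC)CC
Why: Standard imidazole-promoted silyl ether formation caps both hydroxyls, TES being small enough next to C2 for the later phosphine addition and removable later beside TIPS.

**Step 6**
Reactants: 11 bis-TES ether
Product: 13 S-ethyl (2E,4R)-4-[(4R,5S)-5-formyl-2,2-dimethyl-1,3-dioxolan-4-yl]-4-(triethylsilyloxy)but-2-enethioate, via alkoxysulfonium chloride 12 (not isolated)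
Conditions: (COCl)2 (4 equiv), DMSO (8 equiv), CH2Cl2, −78 to −40 °C; then Et3N (15 equiv), −78 to −20 °C; used crude
Reagents that add atoms: none
Why: In the Swern oxidation of silyl ethers the activated sulfoxide displaces only the unhindered primary TES group, and the resulting alkoxysulfonium salt collapses with amine at low temperature to the C6 aldehyde without enolising C5 or touching the secondary TES ether, acetonide or thiol ester.

**Step 7**
Reactants: 13 enethioate aldehyde
Product: 16 S-ethyl (3R,4R,5R,6S)-6-hydroxy-4,5-(isopropylidenedioxy)-3-(triethylsilyloxy)cyclohex-1-ene-1-carbothioate (3β,4α,5α,6β), via phosphonium enolate 14 (not isolated), via phosphonium aldolate 15 (not isolated)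
Conditions: PMe3 (30 mol %, 1 M in toluene), degassed CH2Cl2 (0.02 M), rt
Reagents that add atoms: none
Why: PMe3 adds reversibly to C2 to give enolate 14, whose C1 attacks the C6 aldehyde and forms the C1–C6 bond (aldolate 15); a C1–H to oxygen proton shift and E1cB loss of the phosphine then restore the C1=C2 alkene inside the new ring, so the alkene geometry of 13 is immaterial. This is the phosphine-catalysed intramolecular Morita–Baylis–Hillman reaction, known for formyl-tethered enones, enoates and, most efficiently for cyclohexenols, enethioates. The carbocycle closes in a 6-(enolexo)-exo-trig aldol mode, helped by the cis-dioxolane that folds C1 towards C6. C6 is set by the ring template and not by an open-chain Felkin–Anh or Cornforth model, both of which point to the erythro (ring-cis) isomer and lose their steric basis once the nucleophile is tethered through C4: in the chair-like closure with C3–OTES and C4–O equatorial and C5–O axial, the aldehyde oxygen sits axial, anti to C5–O with opposed dipoles and within reach of the C2 phosphonium, whereas the cis aldolate needs either a gauche O5/O6 array pressed against the C1 acyl group or a syn-diaxial O4/O6 contact. Because the aldol step is reversible and proton transfer is product-determining, the less strained 6β aldolate should drain to 16, in which the hydroxyl lies on the convex face, pseudoaxial and free of A(1,2) strain with the acyl group. The step needs cyclisation to outrun C5 epimerisation, β-elimination of C4–O and intermolecular coupling, which the activated thiol ester, the small and weakly basic phosphine, the absence of metal alkoxides and high dilution should secure.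

**Step 8**
Reactants: 16 cyclohexenol
Product: 17 S-ethyl 4α,5α-(isopropylidenedioxy)-3β-(triethylsilyloxy)-6β-(triisopropylsilyloxy)cyclohex-1-ene-1-carbothioate
Conditions: TIPSOTf (1.5 equiv), 2,6-lutidine (3 equiv), CH2Cl2, 0 °C to rt
Reagents that add atoms: triisopropylsilyl trifluoromethanesulfonate, CC(C)[Si](OS(=O)(=O)C(F)(F)F)(C(C)C)C(C)C
Why: Silylation with a silyl triflate and a hindered pyridine base is the usual way to cap a crowded secondary allylic alcohol, and TIPS is chosen to outlast the later acid steps and to bias the ring conformation.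

**Step 9**
Reactants: 17 thiol ester
Product: 18 [4α,5α-(isopropylidenedioxy)-3β-(triethylsilyloxy)-6β-(triisopropylsilyloxy)cyclohex-1-en-1-yl]methanol
Conditions: i-Bu2AlH (3.5 equiv), CH2Cl2, −78 to −20 °C; aq. potassium sodium tartrate
Reagents that add atoms: none
Why: Excess aluminium hydride reduces the conjugated thiol ester in the 1,2-sense through the enal to the primary allylic alcohol, conditions under which silyl ethers and the acetonide are inert.

**Step 10**
Reactants: 18 allylic alcohol; 19 benzoyl chloride
Product: 20 [4α,5α-(isopropylidenedioxy)-3β-(triethylsilyloxy)-6β-(triisopropylsilyloxy)cyclohex-1-en-1-yl]methyl benzoate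
Conditions: BzCl (1.2 equiv), pyridine (3 equiv), DMAP (cat.), CH2Cl2, 0 °C
Reagents that add atoms: benzoyl chloride (19), O=C(Cl)c1ccccc1
Why: DMAP-catalysed esterification of the only free hydroxyl installs the C7 benzoate without any selectivity issue.

**Step 11**
Reactants: 20 C7 benzoate
Product: 21 [3β-hydroxy-4α,5α-(isopropylidenedioxy)-6β-(triisopropylsilyloxy)cyclohex-1-en-1-yl]methyl benzoate
Conditions: PPTS (20 mol %), MeOH/CH2Cl2 (1:1), 0 °C
Reagents that add atoms: none
Why: Acid-catalysed methanolysis distinguishes silyl ethers by bulk, so the TES ether should cleave much faster than the TIPS ether, while the ring-fused acetonide and the benzoate survive this weak acid.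

**Step 12**
Reactants: 21 C3 alcohol; 22 acetic anhydride
Product: 23 [3β-acetoxy-4α,5α-(isopropylidenedioxy)-6β-(triisopropylsilyloxy)cyclohex-1-en-1-yl]methyl benzoate
Conditions: Ac2O (2 equiv), pyridine, DMAP (cat.), CH2Cl2, 0 °C to rt
Reagents that add atoms: acetic anhydride (22), CC(=O)OC(C)=O
Why: DMAP-catalysed acetylation of the single free hydroxyl proceeds with retention at C3 because only the O–H bond is involved.

**Step 13**
Reactants: 23 acetonide
Product: 24 [3β-acetoxy-4α,5α-dihydroxy-6β-(triisopropylsilyloxy)cyclohex-1-en-1-yl]methyl benzoate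
Conditions: TFA/H2O (9:1), CH2Cl2, 0 °C
Reagents that add atoms: none
Why: Aqueous-acid ketal hydrolysis at low temperature frees the cis C4,C5-diol, while the acid-robust TIPS ether and the esters persist and acid-promoted acetyl migration stays slow.

**Step 14**
Reactants: 24 cis-diol; 25 trimethyl orthobenzoate
Product: 27 [3β-acetoxy-5α-benzoyloxy-4α-hydroxy-6β-(triisopropylsilyloxy)cyclohex-1-en-1-yl]methyl benzoate, via cyclic orthobenzoate 26 (not isolated)
Conditions: PhC(OMe)3 (3 equiv), CSA (10 mol %), MeCN, rt; then 80% aq. AcOH, 0 °C to rt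
Reagents that add atoms: trimethyl orthobenzoate (25), COC(OC)(OC)c1ccccc1; water, O
Why: Orthoester exchange closes a 2-methoxy-2-phenyl-1,3-dioxolane on the cis-diol, and its mild hydrolysis follows the well-known stereoelectronic preference of six-ring-fused orthoesters to collapse to the axial ester and the equatorial alcohol; A(1,2) strain between C6–OTIPS and C7 holds the half-chair with C6–O pseudoaxial, C5–O axial and C4–O equatorial, so the benzoate should land on O5.

**Step 15**
Reactants: 27 TIPS ether
Product: 28 [(3R,4S,5R,6S)-3-acetoxy-5-benzoyloxy-4,6-dihydroxycyclohex-1-en-1-yl]methyl benzoate (CNP0169028.1)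
Conditions: HF·pyridine (excess), THF, 0 °C to rt (plastic vessel)
Reagents that add atoms: none
Why: Fluoride-driven Si–O cleavage in an acidic medium removes the hindered silyl ether while the three esters and the allylic system stay intact, and the absence of base suppresses acyl migration to O4 or O6.

**Compound list**
1 | D-arabinose | O=C[C@@H](O)[C@H](O)[C@H](O)CO | starting material
2 | 2,2-dimethoxypropane | COC(C)(C)OC | starting material
3 | 3,4-O-isopropylidene-D-arabinopyranose (anomeric mixture) | OC1OC[C@H]2OC(C)(C)O[C@H]2[C@@H]1O | intermediate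
4 | bromoacetyl bromide | O=C(Br)CBr | starting material
5 | ethanethiol | CCS | starting material
6 | S-ethyl bromothioacetate | CCSC(=O)CBr | intermediate
7 | triphenylphosphine | c1ccc(cc1)P(c1ccccc1)c1ccccc1 | starting material
8 | [2-(ethylthio)-2-oxoethyl]triphenylphosphonium bromide | CCSC(=O)C[P+](c1ccccc1)(c1ccccc1)c1ccccc1.[Br-] | intermediate
9 | S-ethyl (triphenylphosphoranylidene)thioacetate | CCSC(=O)C=P(c1ccccc1)(c1ccccc1)c1ccccc1 | intermediate
10 | S-ethyl (E)-2,3-dideoxy-5,6-O-isopropylidene-1-thio-D-arabino-hept-2-enonate | OC[C@H]1OC(C)(C)O[C@H]1[C@H](O)/C=C/C(=O)SCC | intermediate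
11 | 4,7-bis-O-triethylsilyl derivative of 10 | CC[Si](CC)(CC)OC[C@H]1OC(C)(C)O[C@H]1[C@H](O[Si](CC)(CC)CC)/C=C/C(=O)SCC | intermediate
12 | C6 alkoxydimethylsulfonium chloride | C[S+](C)OC[C@H]1OC(C)(C)O[C@H]1[C@H](O[Si](CC)(CC)CC)/C=C/C(=O)SCC.[Cl-] | intermediate
13 | S-ethyl (2E,4R)-4-[(4R,5S)-5-formyl-2,2-dimethyl-1,3-dioxolan-4-yl]-4-(triethylsilyloxy)but-2-enethioate | O=C[C@H]1OC(C)(C)O[C@H]1[C@H](O[Si](CC)(CC)CC)/C=C/C(=O)SCC | intermediate
14 | C2-trimethylphosphonium thioester enolate (C2 undefined) | O=C[C@H]1OC(C)(C)O[C@H]1[C@H](O[Si](CC)(CC)CC)C([P+](C)(C)C)C=C([O-])SCC | intermediate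
15 | C2-trimethylphosphonium C6-aldolate (C1 and C2 undefined) | CC[Si](CC)(CC)O[C@@H]1C([P+](C)(C)C)C(C(=O)SCC)[C@H]([O-])[C@H]2OC(C)(C)O[C@@H]12 | intermediate
16 | S-ethyl (3R,4R,5R,6S)-6-hydroxy-4,5-(isopropylidenedioxy)-3-(triethylsilyloxy)cyclohex-1-ene-1-carbothioate | CC[Si](CC)(CC)O[C@@H]1C=C(C(=O)SCC)[C@H](O)[C@H]2OC(C)(C)O[C@@H]12 | intermediate
17 | 6β-O-TIPS ether of 16 | CC[Si](CC)(CC)O[C@@H]1C=C(C(=O)SCC)[C@H](O[Si](C(C)C)(C(C)C)C(C)C)[C@H]2OC(C)(C)O[C@@H]12 | intermediate
18 | [4α,5α-(isopropylidenedioxy)-3β-(triethylsilyloxy)-6β-(triisopropylsilyloxy)cyclohex-1-en-1-yl]methanol | CC[Si](CC)(CC)O[C@@H]1C=C(CO)[C@H](O[Si](C(C)C)(C(C)C)C(C)C)[C@H]2OC(C)(C)O[C@@H]12 | intermediate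
19 | benzoyl chloride | O=C(Cl)c1ccccc1 | starting material
20 | C7 benzoate of 18 | CC[Si](CC)(CC)O[C@@H]1C=C(COC(=O)c3ccccc3)[C@H](O[Si](C(C)C)(C(C)C)C(C)C)[C@H]2OC(C)(C)O[C@@H]12 | intermediate
21 | [3β-hydroxy-4α,5α-(isopropylidenedioxy)-6β-(triisopropylsilyloxy)cyclohex-1-en-1-yl]methyl benzoate | O[C@@H]1C=C(COC(=O)c3ccccc3)[C@H](O[Si](C(C)C)(C(C)C)C(C)C)[C@H]2OC(C)(C)O[C@@H]12 | intermediate
22 | acetic anhydride | CC(=O)OC(C)=O | starting material
23 | [3β-acetoxy-4α,5α-(isopropylidenedioxy)-6β-(triisopropylsilyloxy)cyclohex-1-en-1-yl]methyl benzoate | CC(=O)O[C@@H]1C=C(COC(=O)c3ccccc3)[C@H](O[Si](C(C)C)(C(C)C)C(C)C)[C@H]2OC(C)(C)O[C@@H]12 | intermediate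
24 | [3β-acetoxy-4α,5α-dihydroxy-6β-(triisopropylsilyloxy)cyclohex-1-en-1-yl]methyl benzoate | CC(=O)O[C@@H]1C=C(COC(=O)c2ccccc2)[C@H](O[Si](C(C)C)(C(C)C)C(C)C)[C@@H](O)[C@H]1O | intermediate
25 | trimethyl orthobenzoate | COC(OC)(OC)c1ccccc1 | starting material
26 | 4α,5α-(α-methoxybenzylidenedioxy) orthobenzoate of 24 (orthoester carbon undefined) | CC(=O)O[C@@H]1C=C(COC(=O)c3ccccc3)[C@H](O[Si](C(C)C)(C(C)C)C(C)C)[C@H]2OC(OC)(c3ccccc3)O[C@@H]12 | intermediate
27 | [3β-acetoxy-5α-benzoyloxy-4α-hydroxy-6β-(triisopropylsilyloxy)cyclohex-1-en-1-yl]methyl benzoate | CC(=O)O[C@@H]1C=C(COC(=O)c2ccccc2)[C@H](O[Si](C(C)C)(C(C)C)C(C)C)[C@@H](OC(=O)c2ccccc2)[C@H]1O | intermediate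
28 | [(3R,4S,5R,6S)-3-acetoxy-5-benzoyloxy-4,6-dihydroxycyclohex-1-en-1-yl]methyl benzoate | CC(=O)O[C@@H]1C=C(COC(=O)c2ccccc2)[C@H](O)[C@@H](OC(=O)c2ccccc2)[C@H]1O | target

**Step count**
Total step count: 15.
Longest linear sequence: 14 steps (steps 2 to 15, from bromoacetyl bromide). The count from D-arabinose is 13.

**Steps most likely to fail**

1. **Step 7.**
 - Risk: phosphine addition at the γ-branched C2 may be slow. Enolisation of the aldehyde (epimerisation at C5, β-elimination of the C4–O bond) and intermolecular coupling could then compete. Facial selectivity at C6 may also be incomplete.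
 - Fallback: this forms the same C1–C6 bond but uses a stoichiometric sulfur nucleophile in place of catalysis, and it sets out from 13. EtSLi (from EtSH and n-BuLi) in THF at −78 °C should trigger a thia-Michael/aldol cascade, in which thiolate exchange at the thiol ester is degenerate, to give the 2-ethylthio aldol adduct F1. One equivalent of mCPBA in CH2Cl2 at −78 °C should oxidise only the dialkyl sulfide to the ethyl sulfoxide F2. Warming F2 in toluene over solid NaHCO3 should bring about syn-elimination towards the acidic C1–H, which comes back to the route at 16.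

2. **Step 14.**
 - Risk: regiocontrol in the collapse of the hemiorthoester may be lost if the half-chair is less biased than expected. Benzoyl migration from O5 to O4 may also occur during hydrolysis and purification.
 - Fallback: this replaces stereoelectronic control by steric differentiation and sets out from 24. TESCl (1.05 equiv) and imidazole in CH2Cl2 at −40 °C should silylate the equatorial, less shielded O4 to give the 4-O-TES ether F3. BzCl, DMAP and pyridine at rt should then acylate the remaining axial O5 to give the 5-O-benzoate F4. HF·pyridine in THF should strip both silyl groups in one operation, coming back to the route at 28.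

3. **Step 4.**
 - Risk: ring opening of the lactol may be slow. The liberated primary hydroxyl may add in conjugate fashion to the activated acceptor. Any Z isomer may lactonise through the free γ-hydroxyl.
 - Fallback: the acceptor is introduced only after both hydroxyls are capped, and the sequence sets out from 3. Ph3P=CH2 (from Ph3PCH3Br and KOt-Bu, 3.5 equiv) in THF at 0 °C to rt should give the terminal alkene diol F5. TESCl and imidazole should convert it into the bis-TES alkene F6. Cross metathesis of F6 with S-ethyl thioacrylate (second-generation Hoveyda–Grubbs catalyst, CH2Cl2, 40 °C) should deliver the E-enethioate and come back to the route at 11.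

**Further compounds**
F1 | step 7 | S-ethyl 2-(ethylthio)-6β-hydroxy-4α,5α-(isopropylidenedioxy)-3β-(triethylsilyloxy)cyclohexane-1-carbothioate (C1 and C2 undefined) | CC[Si](CC)(CC)O[C@@H]1C(SCC)C(C(=O)SCC)[C@H](O)[C@H]2OC(C)(C)O[C@@H]12
F2 | step 7 | S-ethyl 2-(ethylsulfinyl)-6β-hydroxy-4α,5α-(isopropylidenedioxy)-3β-(triethylsilyloxy)cyclohexane-1-carbothioate (C1, C2 and sulfur undefined) | CC[Si](CC)(CC)O[C@@H]1C(S(=O)CC)C(C(=O)SCC)[C@H](O)[C@H]2OC(C)(C)O[C@@H]12
F3 | step 14 | [3β-acetoxy-5α-hydroxy-4α-(triethylsilyloxy)-6β-(triisopropylsilyloxy)cyclohex-1-en-1-yl]methyl benzoate | CC(=O)O[C@@H]1C=C(COC(=O)c2ccccc2)[C@H](O[Si](C(C)C)(C(C)C)C(C)C)[C@@H](O)[C@H]1O[Si](CC)(CC)CC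
F4 | step 14 | [3β-acetoxy-5α-benzoyloxy-4α-(triethylsilyloxy)-6β-(triisopropylsilyloxy)cyclohex-1-en-1-yl]methyl benzoate | CC(=O)O[C@@H]1C=C(COC(=O)c2ccccc2)[C@H](O[Si](C(C)C)(C(C)C)C(C)C)[C@@H](OC(=O)c2ccccc2)[C@H]1O[Si](CC)(CC)CC
F5 | step 4 | 1,2-dideoxy-4,5-O-isopropylidene-D-arabino-hex-1-enitol | OC[C@H]1OC(C)(C)O[C@H]1[C@H](O)C=C
F6 | step 4 | 1,2-dideoxy-4,5-O-isopropylidene-3,6-bis-O-(triethylsilyl)-D-arabino-hex-1-enitol | CC[Si](CC)(CC)OC[C@H]1OC(C)(C)O[C@H]1[C@H](O[Si](CC)(CC)CC)C=C
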